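Ring B, the pyran O5–C6–C6a–C11a–C11b–C4a, is disconnected at C6a: without that carbon it is the furanone ring of a benzofuran-3(2H)-one built on ring A, and C6a is also the atom that carries ring D. The key step therefore adds an aryl(chloro)carbene bearing ring D across the C2=C3 bond of the derived 3-silyloxybenzofuran; the cyclopropane opens with loss of chloride and silyl, so the five-membered ring becomes the six-membered pyranone of an isoflavone with C6–C6a and C6a–C11a formed together. Asymmetric transfer hydrogenation with dynamic kinetic resolution and acid cyclisation then set C6a and C11a and close the dihydrofuran ring.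

Key step: step 9

Remark: the SMILES is read as the cis-fused (6aS,11aS) pterocarpan; pterocarpan numbering is used for the target, flavonoid numbering for the isoflavone-stage compounds, and nitrile 8 is taken as purchasable.

Step 1
Reactants: 1 4,6-dihydroxybenzofuran-3(2H)-one
Product: 2 4-hydroxy-6-(methoxymethoxy)benzofuran-3(2H)-one
Conditions: MOMCl (1.05 equiv), K2CO3, acetone, 0 °C to rt
Reagents that add atoms: chloromethyl methyl ether (MOMCl), COCCl
Why: Williamson etherification (MOM protection) should go selectively at the 6-OH, which is para to the ketone, more acidic and unhindered, while the 4-OH is hydrogen-bonded to the peri carbonyl.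

Step 2
Reactants: 2 4-hydroxy-6-(methoxymethoxy)benzofuran-3(2H)-one; 3 3-chloro-3-methylbut-1-yne
Product: 4 6-(methoxymethoxy)-4-[(2-methylbut-3-yn-2-yl)oxy]benzofuran-3(2H)-one
Conditions: K2CO3, KI (cat.), CuI (copper monoiodide, cat.), acetone, 55 °C
Reagents that add atoms: none
Why: copper-assisted O-alkylation of the remaining phenoxide with the tertiary propargylic chloride is the standard entry to aryl 1,1-dimethylpropargyl ethers.

Step 3
Reactants: 4 6-(methoxymethoxy)-4-[(2-methylbut-3-yn-2-yl)oxy]benzofuran-3(2H)-one
Product: 5 5-(methoxymethoxy)-2,2-dimethyl-2H-furo[2,3-h]chromen-9(8H)-one (the benzofuranone with a 2,2-dimethyl-2H-pyran fused at C4–C5, pyran oxygen on C4)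
Conditions: xylenes, 140 °C
Reagents that add atoms: none
Why: aromatic propargyl Claisen rearrangement to C5, the only free ortho position, followed by enolisation, 1,5-hydrogen shift and oxa-6π electrocyclisation should give the 2,2-dimethylchromene with its oxygen on C4.

Step 4
Reactants: 5 5-(methoxymethoxy)-2,2-dimethyl-2H-furo[2,3-h]chromen-9(8H)-one
Product: 6 5-(methoxymethoxy)-2,2-dimethyl-3,4-dihydro-2H-furo[2,3-h]chromen-9(8H)-one
Conditions: H2 (1 atm), Pd/C (10 wt %), EtOAc, rt
Reagents that add atoms: none
Why: catalytic hydrogenation should saturate the styrene-type chromene double bond, which would otherwise compete for the carbene in step 9, and leave the vinylogous-ester ketone and the MOM ether untouched.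

Step 5
Reactants: 6 5-(methoxymethoxy)-2,2-dimethyl-3,4-dihydro-2H-furo[2,3-h]chromen-9(8H)-one
Product: 7 tert-butyl{[5-(methoxymethoxy)-2,2-dimethyl-3,4-dihydro-2H-furo[2,3-h]chromen-9-yl]oxy}dimethylsilane (the TBS enol ether of 6, a 3-silyloxybenzofuran)
Conditions: KN(SiMe3)2, THF, −78 °C; then TBSCl, −78 to 0 °C
Reagents that add atoms: tert-butyldimethylsilyl chloride (TBSCl), CC(C)(C)[Si](C)(C)Cl
Why: silyl enol ether formation by O-silylation of the potassium enolate, which is an aromatic benzofuran-3-olate and therefore forms readily.

Step 6
Reactants: 8 2-hydroxy-4-methoxybenzonitrile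
Product: 9 4-methoxy-2-(methoxymethoxy)benzonitrile
Conditions: MOMCl, K2CO3, acetone, rt
Reagents that add atoms: chloromethyl methyl ether (MOMCl), COCCl
Why: Williamson etherification protects the phenol that later becomes O11 as a MOM ether, which is stable to the base and oxidant of the next two steps.

Step 7
Reactants: 9 4-methoxy-2-(methoxymethoxy)benzonitrile
Product: 10 4-methoxy-2-(methoxymethoxy)benzamidine hydrochloride
Conditions: LiN(SiMe3)2, THF, 0 °C to rt; then HCl in EtOH (2 equiv), 0 °C, short contact
Reagents that add atoms: lithium bis(trimethylsilyl)amide, [Li+].C[Si](C)(C)[N-][Si](C)(C)C; hydrogen chloride, Cl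
Why: addition of the silylamide to the nitrile and N-desilylation is the standard amidine synthesis, and the cold, stoichiometric acid should spare the aryl MOM ether.

Step 8
Reactants: 10 4-methoxy-2-(methoxymethoxy)benzamidine hydrochloride
Product: 11 3-chloro-3-[4-methoxy-2-(methoxymethoxy)phenyl]-3H-diazirine
Conditions: NaOCl (aq), LiCl, DMSO/pentane, 0 °C to rt; pentane extract kept cold and used at once
Reagents that add atoms: sodium hypochlorite, [Na+].[O-]Cl; lithium chloride, [Li+].[Cl-]
Why: Graham oxidation (N-chlorination, N–N closure and chloride return to carbon) converts amidinium salts into 3-chloro-3-aryldiazirines.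

Step 9
Reactants: 7 tert-butyl{[5-(methoxymethoxy)-2,2-dimethyl-3,4-dihydro-2H-furo[2,3-h]chromen-9-yl]oxy}dimethylsilane; 11 3-chloro-3-[4-methoxy-2-(methoxymethoxy)phenyl]-3H-diazirine
Product: 13 4'-methoxy-2',7-bis(methoxymethoxy)isoflavone carrying a 2,2-dimethyl-3,4-dihydro-2H-pyran ring fused at C5–C6 (ring oxygen on C5), via chlorocyclopropane 12 (not isolated)
Conditions: 11 (3 equiv), Na2CO3, MeCN, 40 °C, dark
Reagents that add atoms: none
Why: Proposed new method: thermal loss of N2 from 11 should give the singlet aryl(chloro)carbene, which adds to the most electron-rich π bond of 7 (the silyl enol ether C8=C9, that is furan C2=C3) to give chlorocyclopropane 12; the epimer with chloride syn to the five-membered ring then opens in the allowed disrotatory cyclopropyl-to-allyl sense with loss of chloride, pushed by the ring-oxygen lone pair and the siloxy group, to an aromatic 4-silyloxybenzopyrylium ion that chloride desilylates to the chromone carbonyl. The closest known reactions are the Ciamician–Dennstedt ring expansion of indoles and pyrroles with arylchlorodiazirines and the dihalocarbene one-carbon ring expansion of cyclic silyl enol ethers and of benzofurans (Parham type); the pairing of an aryl(chloro)carbene with a 3-silyloxybenzofuran is the untested part. No ring is closed from an open chain: the transient three-membered ring forms by cheletropic [2+1] addition and the pyranone arises by its electrocyclic opening, so the furan ring of 7 grows by exactly the carbene carbon, which becomes C3 of the isoflavone (C6a of the target). No stereocentre survives the step, since C6a and C11a are both trigonal in 13. The step needs site selectivity for the enol ether over the arene rings, secured by the silyl enol ether embedded in the furan, and placement of ring D on C3 and not C2, which is structural because the inserted carbon can only end up between the former C2 and C3. The chloride-anti epimer of 12 cannot open directly and is expected to be recycled by ionisation of its donor-stabilised benzylic C–Cl bond.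

Step 10
Reactants: 13 4'-methoxy-2',7-bis(methoxymethoxy)isoflavone carrying the 5,6-fused 2,2-dimethyldihydropyran ring
Product: 16 CNP0207547.1 [(6aS,11aS)-3-hydroxy-9-methoxypterocarpan carrying a 2,2-dimethyl-3,4-dihydro-2H-pyran ring fused at C1–C2 (ring oxygen on C1)], via isoflavanone 14 (not isolated), via cis-isoflavan-4-ol 15 (not isolated)
Conditions: RuCl(p-cymene)[(S,S)-TsDPEN] (5 mol %), HCO2H/Et3N (5:2), EtOAc, 50 °C; then solvent exchange, conc. HCl, MeOH, rt to 40 °C
Reagents that add atoms: none
Why: Noyori–Ikariya asymmetric transfer hydrogenation should first reduce the chromone C2=C3 bond to the configurationally labile isoflavanone 14 and then reduce its ketone with dynamic kinetic resolution to the cis-(3S,4S) alcohol 15 (C4 set by the (S,S) catalyst in its usual sense for aryl ketones, C3 by the faster-reacting of the enol-equilibrated enantiomers), after which acid cleaves both MOM ethers and ionises C4 to a cation that the 2'-phenol captures on the face opposite H-3, so C6a (S) is retained and C11a (S) follows from the only possible cis ring fusion.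

Compound list
1 | 4,6-dihydroxybenzofuran-3(2H)-one | O=C1COc2cc(O)cc(O)c12 | starting material
2 | 4-hydroxy-6-(methoxymethoxy)benzofuran-3(2H)-one | O=C1COc2cc(OCOC)cc(O)c12 | intermediate
3 | 3-chloro-3-methylbut-1-yne | CC(C)(Cl)C#C | starting material
4 | 6-(methoxymethoxy)-4-[(2-methylbut-3-yn-2-yl)oxy]benzofuran-3(2H)-one | O=C1COc2cc(OCOC)cc(OC(C)(C)C#C)c12 | intermediate
5 | 5-(methoxymethoxy)-2,2-dimethyl-2H-furo[2,3-h]chromen-9(8H)-one | O=C1COc2cc(OCOC)c3C=CC(C)(C)Oc3c12 | intermediate
6 | 5-(methoxymethoxy)-2,2-dimethyl-3,4-dihydro-2H-furo[2,3-h]chromen-9(8H)-one | O=C1COc2cc(OCOC)c3CCC(C)(C)Oc3c12 | intermediate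
7 | tert-butyl{[5-(methoxymethoxy)-2,2-dimethyl-3,4-dihydro-2H-furo[2,3-h]chromen-9-yl]oxy}dimethylsilane | CC(C)(C)[Si](C)(C)Oc1coc2cc(OCOC)c3CCC(C)(C)Oc3c12 | intermediate
8 | 2-hydroxy-4-methoxybenzonitrile | COc1ccc(C#N)c(O)c1 | starting material
9 | 4-methoxy-2-(methoxymethoxy)benzonitrile | COCOc1cc(OC)ccc1C#N | intermediate
10 | 4-methoxy-2-(methoxymethoxy)benzamidine hydrochloride | COCOc1cc(OC)ccc1C(=N)N.Cl | intermediate
11 | 3-chloro-3-[4-methoxy-2-(methoxymethoxy)phenyl]-3H-diazirine | COCOc1cc(OC)ccc1C1(Cl)N=N1 | intermediate
12 | 1-silyloxy chlorocyclopropane from [2+1] addition of the carbene to C8=C9 of 7 (racemic, both epimers at the aryl(chloro) carbon) | CC(C)(C)[Si](C)(C)OC12c3c(cc(OCOC)c4CCC(C)(C)Oc34)OC1C2(Cl)c1ccc(OC)cc1OCOC | intermediate (not isolated)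
13 | 4'-methoxy-2',7-bis(methoxymethoxy)isoflavone with a 2,2-dimethyl-3,4-dihydro-2H-pyran ring fused at C5–C6 (ring oxygen on C5) | O=c1c(-c2ccc(OC)cc2OCOC)coc2cc(OCOC)c3CCC(C)(C)Oc3c12 | intermediate
14 | isoflavanone (2,3-dihydro-13, C3 epimerising) | O=C1C(c2ccc(OC)cc2OCOC)COc2cc(OCOC)c3CCC(C)(C)Oc3c12 | intermediate (not isolated)
15 | (3S,4S)-cis-isoflavan-4-ol (4-hydroxy-2,3-dihydro-14) | O[C@H]1[C@@H](c2ccc(OC)cc2OCOC)COc2cc(OCOC)c3CCC(C)(C)Oc3c12 | intermediate (not isolated)
16 | CNP0207547.1, (6aS,11aS)-3-hydroxy-9-methoxypterocarpan with a 2,2-dimethyl-3,4-dihydro-2H-pyran ring fused at C1–C2 (ring oxygen on C1) | COc1ccc2c(c1)O[C@@H]1c3c(cc(O)c4c3OC(C)(C)CC4)OC[C@H]21 | target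

Total step count: 10. Longest linear sequence: 7 steps (steps 1, 2, 3, 4, 5, 9, 10); steps 6–8 form the three-step side branch to 11.

Steps most likely to fail

Step 9 (Proposed new method). The carbene may be consumed by dimerisation or by attack on its own ortho MOM ether before it reaches 7. The chloride-anti cyclopropane may fail to open, or 7 may be desilylated back to 6. The fallback uses known chemistry and keeps the same ring expansion, adding the aryl group afterwards. It sets out from 7: dibromocarbene (CHBr3, KOtBu, pentane, −20 °C to rt) should give, by the established dihalocarbene ring expansion of silyl enol ethers, the 3-bromochromone F1. Separately, commercial 2-bromo-5-methoxyphenol is converted with MOMCl/K2CO3 into 1-bromo-4-methoxy-2-(methoxymethoxy)benzene F2. Bromine–lithium exchange with n-BuLi, B(OiPr)3 and aqueous NH4Cl then give [4-methoxy-2-(methoxymethoxy)phenyl]boronic acid F3. Suzuki–Miyaura coupling of F1 with F3 (Pd(PPh3)4, a zerovalent palladium catalyst, Na2CO3, DME/H2O, 80 °C) comes back to the route at isoflavone 13.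

Step 8. The C–Cl bond of the donor-substituted diazirine may ionise, and N2 may be lost exothermically during oxidation, extraction or concentration. The fallback is a carbene source without an N=N bond and sets out from nitrile 9. DIBAL-H (toluene, −78 °C, aqueous work-up) gives 4-methoxy-2-(methoxymethoxy)benzaldehyde F4. Oxalyl chloride with catalytic Ph3PO (CHCl3, 0 °C to rt) converts it into 1-(dichloromethyl)-4-methoxy-2-(methoxymethoxy)benzene F5. Slow addition of KOtBu to F5 and 7 in pentane at −20 °C generates the same aryl(chloro)carbene by α-elimination, and the route is rejoined at 13 by way of 12.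

Step 10. Hydride transfer to the electron-rich, peri-alkoxylated ketone may be slow, so that reduction stalls at 14 or the dynamic kinetic resolution loses selectivity. In the acid stage, loss of H-6a from the C11a cation (E1, through the isoflav-3-ene) may erode enantiomeric purity. The fallback replaces catalytic asymmetric reduction by racemic cis reduction and enzymatic kinetic resolution, and sets out from 13. H2 over Pd/C (EtOAc, rt, stopped after one equivalent) gives isoflavanone 14. LiBH(sec-Bu)3 (THF, −78 °C) reduces it from the face opposite the 3-aryl group to the racemic cis-isoflavan-4-ol F6. Burkholderia cepacia lipase with vinyl acetate (MTBE, 30 °C) is expected, by the empirical rule for secondary carbinols, to acylate the (4R) enantiomer to the (3R,4R)-acetate F7. That leaves (3S,4S)-15, where the route is rejoined. 15 is then cyclised with the mildest acid that still removes the MOM groups (pyridinium p-toluenesulfonate in MeOH at 50 °C, or brief methanolic HCl at 0 °C).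

Further compounds
F1 | step 9 | 3-bromo-7-(methoxymethoxy)chromone with a 2,2-dimethyl-3,4-dihydro-2H-pyran ring fused at C5–C6 (ring oxygen on C5) | O=c1c(Br)coc2cc(OCOC)c3CCC(C)(C)Oc3c12
F2 | step 9 | 1-bromo-4-methoxy-2-(methoxymethoxy)benzene | COCOc1cc(OC)ccc1Br
F3 | step 9 | [4-methoxy-2-(methoxymethoxy)phenyl]boronic acid | COCOc1cc(OC)ccc1B(O)O
F4 | step 8 | 4-methoxy-2-(methoxymethoxy)benzaldehyde | COCOc1cc(OC)ccc1C=O
F5 | step 8 | 1-(dichloromethyl)-4-methoxy-2-(methoxymethoxy)benzene | COCOc1cc(OC)ccc1C(Cl)Cl
F6 | step 10 | racemic cis-isoflavan-4-ol (15 and its enantiomer) | O[C@H]1[C@@H](c2ccc(OC)cc2OCOC)COc2cc(OCOC)c3CCC(C)(C)Oc3c12.O[C@@H]1[C@H](c2ccc(OC)cc2OCOC)COc2cc(OCOC)c3CCC(C)(C)Oc3c12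
F7 | step 10 | (3R,4R)-cis-isoflavan-4-yl acetate (acetate of the enantiomer of 15) | CC(=O)O[C@@H]1[C@H](c2ccc(OC)cc2OCOC)COc2cc(OCOC)c3CCC(C)(C)Oc3c12
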